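All runs come from a simulation with constants of no real substance, noise included.

In the amber run, where a catalyst joins substrate to coupling partner, time grows 18.0-fold from the first reading to the last, while c(product) grows by a ratio of 2.90, so I look for the moment at which the early straight line gives way to a ceiling.

| flask | substrate | coupling partner | catalyst | time |
|---|---|---|---|---|
| amber | 0.0800 M | 0.240 M | 0.00400 M |  |
| grey | 0.0320 M | 0.192 M | 0.00400 M |  |
| blue | 0.0800 M | 0.720 M | 0.00400 M |  |
| teal | 0.0800 M | 0.240 M | 0.00400 M | 36 h |

| run | time / h | [product] / M |
|---|---|---|
| amber run | 1.0 | 0.0083 |
| amber run | 3.1 | 0.0153 |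
| amber run | 5.9 | 0.0192 |
| amber run | 9.4 | 0.0228 |
| amber run | 13 | 0.0232 |
| amber run | 18 | 0.0241 |
| grey run | 1.0 | 0.0035 |
| grey run | 3.1 | 0.0071 |
| grey run | 5.9 | 0.0115 |
| grey run | 9.4 | 0.0113 |
| grey run | 13 | 0.0132 |
| grey run | 18 | 0.0149 |
| blue run | 1.0 | 0.0164 |
| blue run | 3.1 | 0.0288 |
| blue run | 5.9 | 0.0341 |
| blue run | 9.4 | 0.0368 |
| blue run | 13 | 0.0384 |
| blue run | 18 | 0.0373 |

(readings scatter by 6 × 10⁻⁴ M)

1. reaction order in [substrate] at the outset, round the charge of the amber run, defined at two percent of the substrate turned into product (one fixed amount of product, the same in the runs compared)
2. reaction order in [coupling partner] at the outset, round the charge of the amber run, defined at two percent of the substrate turned into product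
3. product in the teal run at 36 h, as a share of the substrate charged

- Overall: substrate + coupling partner -> product, with catalyst as catalyst.
- Constant volume, constant temperature.
- Bound and free are read together.
- An order is taken over about fifteen percent of the charge, up and down.

I draw the reciprocal of c(product) against the reciprocal of time through the first and last readings of each run, which amounts to c(product) = ceiling × t/(t + τ). For amber the ceiling reads 0.0271 M, and τ, the crossing time at which the early line would reach the ceiling, reads 2.27 h; at that time the curve stands at half of its ceiling.

| run | ceiling | share of substrate charged | crossing time |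
|---|---|---|---|
| amber | 0.0271 M | 33.9% | 2.27 h |
| grey | 0.0184 M | 57.6% | 4.27 h |
| blue | 0.0403 M | 50.4% | 1.46 h |

Reading amber against blue, which share a substrate charge, I see that the blue run, with its larger charge of partner, crosses sooner than amber and under a higher ceiling. Reading amber against grey, I see that the grey run, charged with less substrate and also less partner, crosses later but reaches a larger share of its charge. The teal run has the amber charge, so I use the amber curve: 36 h is 15.9 crossing times, which leaves it 5.93% below the ceiling, and I commit to 31.9% of the substrate charged.

The forecast gives 31.5%, with orders 0.85 in substrate and 0.75 in partner, and judges of the stall: “So the catalyst is dying or being tied up by product.”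

The teal flask gives 31.7% of its substrate charged, and round the amber charge the orders are 1.0 in substrate and 0.88 in partner.

    catalyst + substrate ⇌ catalyst-substrate complex (500.4 /M/h, 914.4 /h)
    catalyst-substrate complex + coupling partner → product + catalyst (1087 /M/h)
    2 substrate → homo dimer (6.336 /M/h)
    2 catalyst ⇌ resting dimer, settled at all times (540.0 /M)

At the teal charge, the first half-life of the substrate by the step to homo dimer alone is 0.986 h, shorter than the amber crossing time. The teal result stands at 93.4% of the ceiling read from the amber run. In the grey run, the crossing time of 4.27 h under the ceiling read there of 0.0184 M puts a quarter of the substrate charged at 3.27 h, and the grey flask arrives there at 3.33 h.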